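Tetralin numbering is used for all ring B compounds (C1 carries the aryl group, C4 is the methylene, C4a/C8a are the fusion carbons); compounds 3–7 use 1,3-benzodioxole numbering.

## Structural features

The target is a 1-aryltetralin cyclolignan. Ring A is a fully differentiated benzene (C5–H, C6–OMe, free hydroxyls on C7 and C8) fused through C4a/C8a to the carbocyclic ring B, which carries a 3,4,5-trimethoxyphenyl group on C1, hydroxymethyl groups on C2 and C3, and an unsubstituted methylene at C4. C1, C2 and C3 are three adjacent stereocentres, (1S,2R,3S): the aryl group is trans to the C2 arm and the two arms are cis to each other. The free catechol is the fragile part (easy oxidation to the o-quinone, with the C8 oxygen peri to the doubly benzylic C1–H), the 1,4-diol can close to a cyclic ether under strong acid, and C1 ionises easily because the C6 methoxy group is para and the C8 oxygen ortho to C8a. The real difficulty is to set the 1,2-trans/2,3-cis triad in one absolute sense on a ring whose only handles are benzylic positions, beside a crowded tri-oxygenated arene. The key step uses two facts: C1 and C4 sit on the adjacent ring A carbons C8a and C4a, which is the pattern of an o-quinodimethane, and the cis C2/C3 pair with its two oxygenated one-carbon arms is a reduced butenolide. An o-tolualdehyde whose formyl carbon becomes C1 and whose methyl carbon becomes C4 can therefore be joined to 2(5H)-furanone across C2=C3, and the oxygen this leaves on C1 sits exactly where the ring A oxygens make its replacement by the aryl group easy.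

## Logic of the disconnections

**17 ⇒ 16.** The last operation frees the C7 and C8 hydroxyls by breaking the two O–C bonds to a ketal carbon. The catechol is the most oxidation-prone part of 17, so it is unmasked only at the end. The gain is that every earlier intermediate is a robust, non-phenolic compound. The demand is a cleavage that touches neither the diarylmethine C1–H nor the diol, which points to neutral hydrogenolysis.

**16 ⇒ 15.** The two primary alcohols are traced back to one γ-lactone (C2–C(=O)–O–CH2–C3). A cis-1,4-diol is simply a reduced cis-fused lactone. The gain is that both arms are tied into one ring that fixes 2,3-cis and is the thermodynamically preferred ring fusion. The demand is a hydride reduction that does not epimerise C2.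

**15 ⇒ 10 + 12.** The C1–aryl bond is cut. C1 is benzylic and its cation is stabilised by the C6 methoxy group (para) and the C8 oxygen (ortho), so the aryl group can arrive as a nucleophile and a hydroxyl can serve as leaving group. The gain is that the whole trimethoxyphenyl ring leaves the skeleton and is replaced by the oxygen that a photoenol cycloaddition installs anyway. The demands are ipso attack on the aryl donor, so that the 3,4,5-pattern is kept, and attack on the face of C1 anti to the C2 substituent, which inverts C1 relative to 10.

**12 ⇒ 11.** The B–F bonds are cut. This turns a commercial boronic acid into a salt that can transfer its aryl group under Lewis acid; the only demand is complete fluoride exchange.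

**10 ⇒ 7 + 8 (through 9).** C1–C2 and C3–C4 are cut together. These are the two bonds of a [4+2] cycloadduct between a hydroxy-o-quinodimethane and a cis alkene. The gain is the largest of the route: ring B, two C–C bonds and three stereocentres arise from two achiral fragments. The demands are these:
- the dienol with the outward hydroxyl must form cleanly;
- its hydroxyl-bearing terminus must pair with the α-carbon of the lactone;
- the approach must be endo;
- one face must be selected by a chiral titanium template.

The ketal carbon of 7 carries no hydrogen, so the excited carbonyl has nothing to abstract except the methyl hydrogen.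

**7 ⇒ 3 (through 4, 5, 6).** The aryl–CH3 bond is cut. The only free position ortho to the formyl group can be metalated if the aldehyde is masked in the flask as a chelating amino alkoxide. The gain is that the methyl group is added in one operation to a compound with a commercial substitution pattern. The demand is metalation next to the masked formyl carbon and not next to the methoxy group.

**3 ⇒ 1 + 2.** The two O–C bonds of the diphenylmethylene ketal are cut. This ketal has no α-hydrogen, tolerates organolithium, Lewis acid and hydride, and leaves by hydrogenolysis. The demand is only a double O-alkylation of the catechol without touching the aldehyde.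

## Other disconnections considered

**Alternative 1:** Syn bis-alkoxycarbonylation.
- **Cut:** the two exocyclic bonds C2–CO2Me and C3–CO2Me of diester A2, leading back to the (S)-configured 1-aryl-1,4-dihydronaphthalene A1 (benzyl ethers on the C7 and C8 oxygens).
- **Forward key step:** oxidative double methoxycarbonylation of C2=C3 with Pd(O2CCF3)2, CO and methanol, benzoquinone returning zerovalent palladium to divalent palladium. Methoxycarbonyl-palladation, CO insertion and methanolysis deliver both ester groups to one face.
- **In its favour:** syn delivery makes 2,3-cis a mechanistic certainty, and the pseudoaxial C1 aryl group should send the metal to the far face (1,2-trans). The aryl group is on C1 from the start, so no cationic arylation and no facial question at C1 arises; on this point the alternative is better than the chosen plan. The benzyl ethers should come off by hydrogenolysis at least as readily as the diphenylmethylene ketal (equal or better).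
- **Against it here:** the step closes no ring and creates two of the three stereocentres, so A1 must be made as a single enantiomer by separate asymmetric chemistry. Its C1–H is doubly benzylic and allylic, and divalent palladium with benzoquinone is also a dehydrogenating system, so aromatisation of ring B or migration of the double bond into conjugation would erase C1. An unstrained internal ring alkene is a slow substrate for this carbonylation, and pressurised CO is a hazard.
- **Comparison:** structurally, the chosen plan builds ring B from two achiral fragments, while this plan decorates a ring that must already exist in enantioenriched form. Mechanistically, both rely on suprafacial addition to a cis alkene for 2,3-cis, but the chosen plan draws its absolute configuration from a reagent and this one from an earlier stereocentre that the key conditions endanger. The endgame after A2 (LiAlH4, hydrogenolysis) is of equal length, but the way to A1 would probably cost clearly more than the two steps that lead to 7.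

**Alternative 2:** Enamine closure onto an o-quinone methide.
- **Cut:** the C1–C2 bond only, leading from the tricyclic lactol A5 back to carbinol A3. In A3 ring A carries the diaryl carbinol (future C1) on C8a next to a free C8 hydroxyl, and on C4a a methylene (C4) bound to C3 of a γ-lactol.
- **Forward key step:** acid ionises the carbinol to the o-quinone methide A4 (C8=O, C8a=C1), while a diarylprolinol silyl ether with benzoic acid opens the lactol to its C2 enamine. C2 adds to C1 in a six-membered closure, ring A rearomatises and the lactol closes again, cis-fused.
- **In its favour:** the target's own C8 hydroxyl is the activating group, the aryl group is already on C1, and C1 and C2 are set together under catalyst control. The amine is catalytic and neither ultraviolet light nor stoichiometric titanium is needed (better on these points). A5 needs only NaBH4 where the chosen plan needs LiAlH4 (equal or better).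
- **Against it here:** one ring bond is formed instead of two, and C3 must be set in an earlier asymmetric step and then match the catalyst. The 2,3-cis outcome hinges on enamine geometry at a C2 centre that stays epimerisable through that same enamine. A4 can be captured by the lactol hydroxyl, by water or by a second phenol. Telling the C7 and C8 oxygens apart adds protecting-group steps.
- **Comparison:** structurally, A3 is a far more elaborate precursor than 7 plus 8. Mechanistically, both plans exploit the donor oxygens of ring A at C1, here for C–C closure and in the chosen plan for arylation. In step economy the shorter endgame is outweighed by the length of the way to A3, so the total would probably exceed seven steps by a wide margin.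

**Alternative 3:** Hydroxymethyl radical addition with lactone capture.
- **Cut:** the C3–CH2OH bond and the lactone C–O bond of A7, leading back to the (S)-1-aryl-1,4-dihydronaphthalene-2-carboxylate A6 (ester on C2, C2=C3).
- **Forward key step:** the hydroxymethyl radical, made from methanol by hydrogen-atom transfer (Ir[dF(CF3)ppy]2(dtbbpy)PF6, quinuclidine, Bu4N H2PO4, visible light), adds to the β-carbon C3 (a Giese addition). The α-radical is reduced and protonated at C2, and the new hydroxyl closes the cis-fused lactone onto the C2 ester.
- **In its favour:** A7 is the same compound as 15, so the last two steps are identical (equal). Methanol is the C1 source, the metal is catalytic and the light is visible (better on these points). The aryl group is in place before the key step, and lactone closure funnels C2 into the cis-fused, 1,2-trans arrangement.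
- **Against it here:** only one C–C bond and no carbocycle is formed. The single stereo-determining event is a 1,3-induction from C1 to C3 across ring B, which is a weak control element. The C1–H of A6 is doubly benzylic and γ to the unsaturated ester, so the amine base can isomerise the alkene into conjugation with both rings, and the hydrogen-abstracting quinuclidinium radical cation can attack C1–H or C4–H in competition with methanol; either process destroys the C1 stereocentre or aromatises ring B.
- **Comparison:** structurally, this plan reaches 15 from an enantioenriched bicyclic ester that itself needs a multistep asymmetric synthesis, whereas the chosen plan reaches 15 in four linear steps from 1. Mechanistically, the chosen plan sets C2 and C3 in a concerted event and C1 by substitution, while this plan sets C1 first and relays it. In step economy it is probably several steps longer.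

Key step: step 3

Assumption: the route is written for the TADDOL enantiomer that leads to (1S,2S,3S)-10; both enantiomers of the ligand are equally available, and a first run shows the sense of induction.

Remark: in 9 the hydroxyl points away from the exocyclic methylene (the geometry usually called the E-dienol); because the neighbouring ring carbon bears oxygen, the formal CIP descriptor of that double bond is Z, and it is the geometry that counts.

## Route

Step 1
Reactants: 1 2,3-dihydroxy-4-methoxybenzaldehyde; 2 dichlorodiphenylmethane
Product: 3 7-methoxy-2,2-diphenyl-1,3-benzodioxole-4-carbaldehyde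
Conditions: Ph2CCl2 (1.3 equiv), K2CO3 (3 equiv), MeCN, 60 °C
Reagents that add atoms: none
Why: Double O-alkylation of the catechol by the benzhydrylic dichloride (ionisation to the chlorodiphenylmethyl cation, then ring closure) forms the cyclic ketal; the aldehyde and the methyl ether are not affected by carbonate.

Step 2
Reactants: 3 7-methoxy-2,2-diphenyl-1,3-benzodioxole-4-carbaldehyde
Product: 7 7-methoxy-5-methyl-2,2-diphenyl-1,3-benzodioxole-4-carbaldehyde, via lithium α-amino alkoxide 4 (not isolated), via ortho-lithiated amino alkoxide 5 (not isolated), via methylated amino alkoxide 6 (not isolated)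
Conditions: Me2NCH2CH2NHMe (1.1 equiv), n-BuLi (1.05 equiv), THF, −20 °C; add 3; n-BuLi (3 equiv), −20 °C, 18 h; MeI (6 equiv), −78 °C to rt; H2O
Reagents that add atoms: iodomethane, CI
Why: In situ protection of the aldehyde as a chelating α-amino alkoxide followed by directed ortho-metalation; the diamine arm holds n-BuLi at C5, the only free position next to the masked formyl carbon, and outranks the methoxy group that would direct to C6. Methylation of the aryllithium and hydrolysis of the carbinolamine return the aldehyde.

Step 3
Reactants: 7 7-methoxy-5-methyl-2,2-diphenyl-1,3-benzodioxole-4-carbaldehyde; 8 furan-2(5H)-one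
Product: 10 γ-lactone of (1S,2S,3S)-1-hydroxy-3-(hydroxymethyl)-6-methoxy-7,8-(diphenylmethylenedioxy)-1,2,3,4-tetrahydronaphthalene-2-carboxylic acid (all-cis hydroxy lactone), via photoenol 9 (not isolated)
Conditions: 8 (3 equiv), Ti(OiPr)4 (2 equiv), TADDOL (2.2 equiv, the enantiomer that furnishes (1S,2S,3S)-10), 4 Å MS, degassed toluene, hν (366 nm), rt; aq. Rochelle salt
Reagents that add atoms: none
Why: Excitation of the aryl aldehyde at 366 nm and intersystem crossing lead to 1,5-hydrogen transfer from the C5 methyl group to the carbonyl oxygen; the dienol with its hydroxyl turned toward the methylene falls back to 7 by a hydrogen shift, whereas 9, with the hydroxyl turned outward, held by the neighbouring ketal oxygen and exchanged onto titanium as a dienolate, lives long enough to be trapped. The closest known reaction type is the Ti(OiPr)4-templated photoenolisation/Diels–Alder reaction of 2-alkoxy-6-methylbenzaldehydes with enones and unsaturated lactones, including its TADDOL-controlled enantioselective form. Ring B is closed by an intermolecular suprafacial [4+2] cycloaddition that forms C1–C2 and C3–C4 in one event, driven by the return of aromaticity to ring A. Regiochemistry: the methylene terminus of 9 has the larger HOMO coefficient and bonds to the β-carbon of 8, so the hydroxyl-bearing C1 ends next to the lactone carbonyl, and a titanium bridge between the enol oxygen and that carbonyl reinforces the pairing. C1: the outward hydroxyl of 9 together with the endo approach enforced by the same bridge places the C1 hydroxyl cis to the C2 carbonyl. C2 and C3: the cis geometry of the ring alkene of 8 is carried over unchanged and gives the cis ring fusion. Absolute configuration: the aryl groups of the TADDOLate on tetravalent titanium block one face of the bound dienolate–dienophile assembly, so one enantiomer of the all-cis adduct should dominate. The step needs clean formation of the outward enol without competing hydrogen abstraction, which the 2,6-disubstitution of the aldehyde and a ketal carbon free of hydrogen secure.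

Step 4
Reactants: 11 3,4,5-trimethoxyphenylboronic acid
Product: 12 potassium trifluoro(3,4,5-trimethoxyphenyl)borate
Conditions: KHF2 (4 equiv), MeOH/H2O, rt
Reagents that add atoms: potassium hydrogen difluoride, [K+].F[H-]F
Why: Standard fluoride exchange at boron converts the boronic acid into its crystalline trifluoroborate salt, which is inert until a Lewis acid removes fluoride.

Step 5
Reactants: 10 all-cis hydroxy lactone; 12 potassium trifluoro(3,4,5-trimethoxyphenyl)borate
Product: 15 γ-lactone of (1S,2R,3S)-3-(hydroxymethyl)-6-methoxy-7,8-(diphenylmethylenedioxy)-1-(3,4,5-trimethoxyphenyl)-1,2,3,4-tetrahydronaphthalene-2-carboxylic acid (aryl trans to C2; cis-fused), via aryldifluoroborane 13 (not isolated), via benzylic cation ion pair 14 (not isolated)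
Conditions: 12 (2 equiv), BF3·OEt2 (2.5 equiv), MeCN/CH2Cl2, −30 to 0 °C
Reagents that add atoms: none
Why: BF3·OEt2 removes fluoride from 12 to give Lewis-acidic 13, which ionises the C1 hydroxyl of 10 to cation 14, stabilised by the para C6 methoxy group and the ortho C8 oxygen; the aryl group then moves from boron to C1 by ipso substitution, which fixes the 3,4,5-pattern (a Lewis acid-mediated SN1 benzylic substitution with an aryltrifluoroborate, Friedel–Crafts type). Attack on the planar C1 should come from the convex face of the cis-fused lactone, anti to the C2–carbonyl bond, so C1 ends inverted relative to 10 (aryl trans to C2) while C2 and C3 are untouched.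

Step 6
Reactants: 15 aryl lactone
Product: 16 [(1S,2R,3S)-6-methoxy-7,8-(diphenylmethylenedioxy)-1-(3,4,5-trimethoxyphenyl)-1,2,3,4-tetrahydronaphthalene-2,3-diyl]dimethanol
Conditions: LiAlH4 (3 equiv), THF, 0 °C to rt; H2O, 15% aq. NaOH, H2O
Reagents that add atoms: none
Why: Hydride reduction of the γ-lactone to the 1,4-diol; reduction is faster than enolisation and the cis lactone is in any case the stable epimer, so C2 keeps its configuration, and the ketal and aryl ethers are inert to LiAlH4.

Step 7
Reactants: 16 ketal-protected diol
Product: 17 [(1S,2R,3S)-7,8-dihydroxy-6-methoxy-1-(3,4,5-trimethoxyphenyl)-1,2,3,4-tetrahydronaphthalene-2,3-diyl]dimethanol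
Conditions: H2 (1 atm), Pd/C (10 wt% palladium on carbon), MeOH/EtOAc, rt; filtration under argon
Reagents that add atoms: none
Why: Catalytic hydrogenolysis of the two benzhydrylic C–O bonds of the diphenylmethylene ketal frees the catechol and diphenylmethane; the C1 methine has no leaving group and the methyl ethers and alcohols are inert, so the stereotriad is not disturbed.

## Compound list

1 | 2,3-dihydroxy-4-methoxybenzaldehyde | COc1ccc(C=O)c(O)c1O | starting material
2 | dichlorodiphenylmethane | ClC(Cl)(c1ccccc1)c1ccccc1 | starting material
3 | 7-methoxy-2,2-diphenyl-1,3-benzodioxole-4-carbaldehyde | COc1ccc(C=O)c2OC(c3ccccc3)(c3ccccc3)Oc12 | intermediate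
4 | lithium (7-methoxy-2,2-diphenyl-1,3-benzodioxol-4-yl){[2-(dimethylamino)ethyl](methyl)amino}methanolate (carbinolamine carbon racemic) | COc1ccc(C([O-])N(C)CCN(C)C)c2OC(c3ccccc3)(c3ccccc3)Oc12.[Li+] | intermediate
5 | 5-lithio derivative of 4 | COc1cc([Li])c(C([O-])N(C)CCN(C)C)c2OC(c3ccccc3)(c3ccccc3)Oc12.[Li+] | intermediate
6 | 5-methyl derivative of 4 | COc1cc(C)c(C([O-])N(C)CCN(C)C)c2OC(c3ccccc3)(c3ccccc3)Oc12.[Li+] | intermediate
7 | 7-methoxy-5-methyl-2,2-diphenyl-1,3-benzodioxole-4-carbaldehyde | COc1cc(C)c(C=O)c2OC(c3ccccc3)(c3ccccc3)Oc12 | intermediate
8 | furan-2(5H)-one | O=C1OCC=C1 | starting material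
9 | photoenol of 7: 4-(hydroxymethylidene)-7-methoxy-5-methylidene-2,2-diphenyl-4,5-dihydro-1,3-benzodioxole, hydroxyl anti to the methylidene | O/C=C1/C(=C)C=C(OC)C2=C1OC(c1ccccc1)(c1ccccc1)O2 | intermediate
10 | γ-lactone of (1S,2S,3S)-1-hydroxy-3-(hydroxymethyl)-6-methoxy-7,8-(diphenylmethylenedioxy)-1,2,3,4-tetrahydronaphthalene-2-carboxylic acid | COc1cc2c(c3OC(c4ccccc4)(c4ccccc4)Oc13)[C@@H](O)[C@@H](C(=O)O3)[C@@H](C3)C2 | intermediate
11 | 3,4,5-trimethoxyphenylboronic acid | COc1cc(B(O)O)cc(OC)c1OC | starting material
12 | potassium trifluoro(3,4,5-trimethoxyphenyl)borate | COc1cc([B-](F)(F)F)cc(OC)c1OC.[K+] | intermediate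
13 | difluoro(3,4,5-trimethoxyphenyl)borane | COc1cc(B(F)F)cc(OC)c1OC | intermediate
14 | C1 benzylic cation of 10 paired with difluoro(hydroxy)(3,4,5-trimethoxyphenyl)borate | COc1cc2c(c3OC(c4ccccc4)(c4ccccc4)Oc13)[CH+][C@@H](C(=O)O3)[C@@H](C3)C2.O[B-](F)(F)c1cc(OC)c(OC)c(OC)c1 | intermediate
15 | γ-lactone of (1S,2R,3S)-3-(hydroxymethyl)-6-methoxy-7,8-(diphenylmethylenedioxy)-1-(3,4,5-trimethoxyphenyl)-1,2,3,4-tetrahydronaphthalene-2-carboxylic acid | COc1cc2c(c3OC(c4ccccc4)(c4ccccc4)Oc13)[C@H](c1cc(OC)c(OC)c(OC)c1)[C@@H](C(=O)O3)[C@@H](C3)C2 | intermediate
16 | [(1S,2R,3S)-6-methoxy-7,8-(diphenylmethylenedioxy)-1-(3,4,5-trimethoxyphenyl)-1,2,3,4-tetrahydronaphthalene-2,3-diyl]dimethanol | COc1cc2c(c3OC(c4ccccc4)(c4ccccc4)Oc13)[C@H](c1cc(OC)c(OC)c(OC)c1)[C@@H](CO)[C@@H](CO)C2 | intermediate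
17 | [(1S,2R,3S)-7,8-dihydroxy-6-methoxy-1-(3,4,5-trimethoxyphenyl)-1,2,3,4-tetrahydronaphthalene-2,3-diyl]dimethanol | COc1cc2c(c(O)c1O)[C@H](c1cc(OC)c(OC)c(OC)c1)[C@@H](CO)[C@@H](CO)C2 | target

## Step count and least certain steps

Total step count: 7. Longest linear sequence: 6 (steps 1, 2, 3, 5, 6, 7); step 4 is a one-step side branch.

**Step 3 (key step).** The most likely failure is poor facial selectivity together with low conversion. The dienol of 7 can bind titanium through both the enol oxygen and the neighbouring ketal oxygen, which may push the furanone off the chiral metal centre so that an untemplated, racemic cycloaddition competes, while return of the enol to 7 by hydrogen shift lowers throughput. The fallback puts the chirality into the dienophile instead of the ligand. It sets out from 7, which is irradiated at 366 nm in toluene with Ti(OiPr)4 but without chiral ligand, together with the enantiopure acetal (5S)-5-[(1S,2R,5S)-menthyloxy]furan-2(5H)-one F1. This is the known crystalline acetal of (+)-menthol, and its menthyloxy group blocks one face of the alkene. The expected adduct is the menthyloxy-substituted all-cis hydroxy lactone F2. Arylation with 12 and BF3·OEt2 as in step 5 should give the menthyloxy aryl lactone F3. LiAlH4 then reduces the lactone carbonyl and, after loss of menthol, the acetal carbon to primary alcohols, so the sequence comes back to the route at 16 without an extra step.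

**Step 2.** The most likely failure is metalation at the wrong site (C6, next to the methoxy group) or incomplete metalation, because three ether oxygens compete with the amino alkoxide for the base. The fallback uses a stronger, non-transient director and sets out from 3. Oxidation with NaClO2/NaH2PO4/2-methyl-2-butene gives 7-methoxy-2,2-diphenyl-1,3-benzodioxole-4-carboxylic acid F4. Condensation with diethylamine gives the N,N-diethylamide F5. Treatment with s-BuLi/TMEDA at −78 °C and then MeI gives the 5-methyl amide F6, since a tertiary amide outranks every ether as director. Reduction to the aldehyde level with Cp2Zr(H)Cl comes back to the route at 7.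

**Step 5.** Three processes could go wrong: loss of the C2 proton from cation 14 (elimination into conjugation with the lactone) outrunning aryl transfer, collapse of the ion pair on the face the hydroxyl has just left (1,2-cis), or bond formation at a ring position ortho to boron instead of ipso. The fallback uses a neutral arene nucleophile followed by etherification and sets out from 10. BF3·OEt2 and an excess of 2,6-dimethoxyphenol, which reacts para to its hydroxyl, should give the 1-(4-hydroxy-3,5-dimethoxyphenyl) lactone F7 under steric control by the lactone ring. O-Methylation (MeI, K2CO3, acetone; the cis lactone is the stable epimer, so the base is tolerated) comes back to the route at 15.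

**Step 7.** The most likely failure is sluggish hydrogenolysis of the hindered benzhydrylic C–O bonds, with partial cleavage and oxidation of the electron-rich catechol during long handling. The fallback moves the deprotection ahead of the reduction and uses acidolysis; it sets out from 15. TFA/H2O/CH2Cl2 should cleave the ketal to the catechol lactone F8 and benzophenone. This is done at the lactone stage because the 1,4-diol of 16 could close to a tetrahydrofuran under acid. LiAlH4 in THF with a dilute acid work-up then comes back to the route at 17.

## Further compounds

F1 | step 3 | (5S)-5-[(1S,2R,5S)-menthyloxy]furan-2(5H)-one | CC(C)[C@H]1CC[C@H](C)C[C@@H]1O[C@H]1OC(=O)C=C1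
F2 | step 3 | analogue of 10 carrying an (S)-configured (1S,2R,5S)-menthyloxy group on the lactone O–CH carbon, trans to the C3–C4 bond | COc1cc2c(c3OC(c4ccccc4)(c4ccccc4)Oc13)[C@@H](O)[C@@H](C(=O)O3)[C@@H]([C@H]3O[C@H]1C[C@@H](C)CC[C@@H]1C(C)C)C2
F3 | step 3 | analogue of 15 carrying the same menthyloxy group on the lactone O–CH carbon | COc1cc2c(c3OC(c4ccccc4)(c4ccccc4)Oc13)[C@H](c1cc(OC)c(OC)c(OC)c1)[C@@H](C(=O)O3)[C@@H]([C@H]3O[C@H]1C[C@@H](C)CC[C@@H]1C(C)C)C2
F4 | step 2 | 7-methoxy-2,2-diphenyl-1,3-benzodioxole-4-carboxylic acid | COc1ccc(C(=O)O)c2OC(c3ccccc3)(c3ccccc3)Oc12
F5 | step 2 | N,N-diethyl-7-methoxy-2,2-diphenyl-1,3-benzodioxole-4-carboxamide | COc1ccc(C(=O)N(CC)CC)c2OC(c3ccccc3)(c3ccccc3)Oc12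
F6 | step 2 | N,N-diethyl-7-methoxy-5-methyl-2,2-diphenyl-1,3-benzodioxole-4-carboxamide | COc1cc(C)c(C(=O)N(CC)CC)c2OC(c3ccccc3)(c3ccccc3)Oc12
F7 | step 5 | γ-lactone of (1S,2R,3S)-1-(4-hydroxy-3,5-dimethoxyphenyl)-3-(hydroxymethyl)-6-methoxy-7,8-(diphenylmethylenedioxy)-1,2,3,4-tetrahydronaphthalene-2-carboxylic acid | COc1cc2c(c3OC(c4ccccc4)(c4ccccc4)Oc13)[C@H](c1cc(OC)c(O)c(OC)c1)[C@@H](C(=O)O3)[C@@H](C3)C2
F8 | step 7 | γ-lactone of (1S,2R,3S)-7,8-dihydroxy-3-(hydroxymethyl)-6-methoxy-1-(3,4,5-trimethoxyphenyl)-1,2,3,4-tetrahydronaphthalene-2-carboxylic acid | COc1cc2c(c(O)c1O)[C@H](c1cc(OC)c(OC)c(OC)c1)[C@@H](C(=O)O3)[C@@H](C3)C2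
A1 | alternative 1 | (S)-7,8-bis(benzyloxy)-6-methoxy-1-(3,4,5-trimethoxyphenyl)-1,4-dihydronaphthalene | COc1cc2c(c(OCc3ccccc3)c1OCc1ccccc1)[C@H](c1cc(OC)c(OC)c(OC)c1)C=CC2
A2 | alternative 1 | dimethyl (1S,2R,3S)-7,8-bis(benzyloxy)-6-methoxy-1-(3,4,5-trimethoxyphenyl)-1,2,3,4-tetrahydronaphthalene-2,3-dicarboxylate | COc1cc2c(c(OCc3ccccc3)c1OCc1ccccc1)[C@H](c1cc(OC)c(OC)c(OC)c1)[C@@H](C(=O)OC)[C@@H](C(=O)OC)C2
A3 | alternative 2 | 4-{3-(benzyloxy)-4-hydroxy-5-[hydroxy(3,4,5-trimethoxyphenyl)methyl]... ring A carbinol with a C4a-methylene-linked γ-lactol (C3 configured as in the target) | COc1cc(C[C@@H]2COC(O)C2)c(C(O)c2cc(OC)c(OC)c(OC)c2)c(O)c1OCc1ccccc1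
A4 | alternative 2 | o-quinone methide from A3 (C8=O, C8a=C1) | O=C1C(OCc2ccccc2)=C(OC)C=C(C[C@@H]2COC(O)C2)C1=Cc1cc(OC)c(OC)c(OC)c1
A5 | alternative 2 | cis-fused tricyclic lactol with C1, C2 and C3 set (C7 benzyl ether, C8 free phenol) | COc1cc2c(c(O)c1OCc1ccccc1)[C@H](c1cc(OC)c(OC)c(OC)c1)[C@@H](C(O)O3)[C@@H](C3)C2
A6 | alternative 3 | methyl (S)-6-methoxy-7,8-(diphenylmethylenedioxy)-1-(3,4,5-trimethoxyphenyl)-1,4-dihydronaphthalene-2-carboxylate | COc1cc2c(c3OC(c4ccccc4)(c4ccccc4)Oc13)[C@H](c1cc(OC)c(OC)c(OC)c1)C(C(=O)OC)=CC2
A7 | alternative 3 | cis-fused aryl lactone, identical with 15 | COc1cc2c(c3OC(c4ccccc4)(c4ccccc4)Oc13)[C@H](c1cc(OC)c(OC)c(OC)c1)[C@@H](C(=O)O3)[C@@H](C3)C2
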